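| setting | violet | flask |
|---|---|---|
| substrate | 0.50 M | 0.50 M |
| first nucleophile | 0.50 M | 0.500 M |
| solid second nucleophile | 0.475 M | 0.475 M |
| remark | the very flask that is asked about, followed so far |  |
| time |  | 10 d |

violet run (percent of the substrate charged)

| time / h | target / % | other capture product / % | substrate / % |
|---|---|---|---|
| 4.00 | 39.5 | 1.8 | 16.9 |
| 8.00 | 51.7 | 4.1 | 2.9 |
| 20.0 | 54.4 | 10.3 | 0 |
| 50.0 | 46.9 | 24.0 | 0 |

(each reading ± 1 percentage point)

- at the start none of the solid second nucleophile is in solution

- ratio of target to other capture product at 80 min
- ratio of target to other capture product at 10 d

**Ratio and time.** The ratio of target to other capture product, the selectivity, falls in the violet run by 1.05 powers of ten while time rises by 1.10. On logarithms the slope is therefore near minus one, and the last reading gives 97.7 h. I call this ratio multiplied by its time the ratio-time product. Divided by the asked times, it gives me 73.3 at 80 min and 0.407 at 10 d.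

**The balance.** My second way uses amounts. A straight line through the later readings of other capture product gives me an estimate of 114% at 10 d, but the solid second nucleophile was charged at 95.0% of the substrate. Taking that as the ceiling and the remainder as target gives me a ratio of 0.0526.

**Which cheats.** The two ways part at 10 d. With the straight line, the ratio from the ratio-time product asks for 160% of the charge as target and other capture product, more than the whole charge, so the straight line and the ratio-time product do not stand together there. I cannot tell from this which of the two cheats, so I commit to the middle of the two logarithms, 0.146. At 80 min I keep 73.3.

**The forecast.** It gives 18 and 0.05, holding that other capture product “looks limited by dissolution of the solid”. Its early ratio is lower than mine.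

**The result.** The flask gives 103 at 80 min and 0.120 at 10 d. At 10.0 d it holds 86.0% of other capture product against 10.3% of target. Its ratio-time product is 137 h at 80 min and 28.8 h at 10 d, on either side of the 97.7 h I read.

    substrate → intermediate (k = 1.24 × 10⁻⁴ /s)
    first nucleophile + intermediate ⇌ target (K = 5.90 /M, k = 2.63 × 10⁻⁴ /M/s)
    second nucleophile + intermediate → other capture product (k = 4.34 × 10⁻⁴ /M/s)
    solid second nucleophile ⇌ second nucleophile, rate k4*(cs4 - [second nucleophile]) while solid is left; crystals form when [second nucleophile] > cs4 (solubility = 38.0 mM, k = 2.51 × 10⁻⁵ /s)

**Second flask.** For a neighbour flask with 0.20 M of first nucleophile, I scale the ratio-time product by that charge, as an assumption of my own, and get 29.3 at 80 min. That neighbour flask computes to 40.7, above my figure by a factor of 1.39, and the asked flask stood above mine by 1.41.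

All runs are simulated with constants of no real substance; scatter was added.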